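**Strategy.** Ring B of the target (C1, C5–C10) is read as a cyclohepta-1,4-diene: the C1=C10 alkene of the target plus a temporary C7=C8 alkene, with C9H2 between them. Such a ring is the product of a [3,3] shift of a cis-divinylcyclopropane (C8–C9–C10), so one thermal step cleaves C8–C10, makes the hindered C5–C6 bond, closes the seven-membered ring and fixes H5/H6 trans. The precursor carries a 3-oxocyclopentenyl group on C10 and a (Z)-PMB enol ether on C8. It is built as a single enantiomer by ligand-controlled Simmons–Smith cyclopropanation, a stereoretentive Negishi coupling and a Stetter/aldol cyclopentenone annulation. C7=C8 later takes up H7 and O8 by hydroboration.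

Key step: step 10

Remark: guaiane numbering is used (ring A: C1–C5; ring B: C1, C5–C10; C15 on C4); PMB = 4-methoxybenzyl. No stereocentre is inverted once set; R/S labels that differ along the sequence (cyclopropane carbons, C6, C7) reflect changed CIP priorities only, and the SMILES strings are authoritative.

Assumption: the (4R,5R)-dioxaborolane shows its usual facial preference with iodoalkene 3, which gives the (1R,2R)-cyclopropane that maps onto 5R,6R of the target.

**Step 1**
Reactants: 1 prop-2-yn-1-ol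
Product: 3 (Z)-3-iodo-2-methylprop-2-en-1-ol, via vinylmagnesium alkoxide 2 (not isolated)
Conditions: MeMgBr (2.5 equiv), CuI (10 mol %), THF, −10 °C → rt; then I2, −78 → 0 °C
Reagents that add atoms: methylmagnesium bromide (C[Mg]Br); iodine (II)
Why: Copper-catalysed anti-carbomagnesiation of the propargylic alkoxide puts methyl on C2 and magnesium on C3 in a five-membered chelate, so iodinolysis with retention should give the iodide cis to CH2OH.

**Step 2**
Reactants: 3 (Z)-3-iodo-2-methylprop-2-en-1-ol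
Product: 4 [(1R,2R)-2-iodo-1-methylcyclopropyl]methanol
Conditions: Zn(CH2I)2·DME (from Et2Zn and CH2I2), (4R,5R)-2-butyl-N,N,N',N'-tetramethyl-1,3,2-dioxaborolane-4,5-dicarboxamide (1.2 equiv), CH2Cl2, −10 °C → rt
Reagents that add atoms: diiodomethane (ICI)
Why: Hydroxyl-directed asymmetric Simmons–Smith cyclopropanation: the dioxaborolane bound to the zinc alkoxide selects one alkene face, and stereospecific syn transfer of CH2 keeps iodine cis to CH2OH, which should set both ring stereocentres (the later C10 and C8).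

**Step 3**
Reactants: 5 (4-methoxyphenyl)methanol; 6 2-chloro-N-methoxy-N-methylacetamide
Product: 7 N-methoxy-2-[(4-methoxybenzyl)oxy]-N-methylacetamide
Conditions: NaH, THF, 0 °C; then 6, Bu4NI (cat.), 0 °C → rt
Reagents that add atoms: none
Why: Williamson ether synthesis, the alkoxide displacing the activated α-chloride by an SN2 reaction.

**Step 4**
Reactants: 7 N-methoxy-2-[(4-methoxybenzyl)oxy]-N-methylacetamide
Product: 8 1-[(4-methoxybenzyl)oxy]-3-methylbutan-2-one
Conditions: i-PrMgCl (1.3 equiv), THF, 0 °C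
Reagents that add atoms: isopropylmagnesium chloride (CC(C)[Mg]Cl)
Why: Weinreb ketone synthesis, in which the chelated tetrahedral adduct prevents a second addition.

**Step 5**
Reactants: 8 1-[(4-methoxybenzyl)oxy]-3-methylbutan-2-one
Product: 10 (Z)-1-[(4-methoxybenzyl)oxy]-3-methylbut-1-en-2-yl trifluoromethanesulfonate, via lithium enolate 9 (not isolated)
Conditions: LiHMDS (1.1 equiv), THF, −78 °C; N-(5-chloropyridin-2-yl)bis(trifluoromethanesulfonimide), −78 → 0 °C
Reagents that add atoms: N-(5-chloropyridin-2-yl)-1,1,1-trifluoro-N-(trifluoromethylsulfonyl)methanesulfonamide (FC(F)(F)S(=O)(=O)N(c1ccc(Cl)cn1)S(=O)(=O)C(F)(F)F)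
Why: Kinetic deprotonation at the less hindered OCH2 gives the lithium-chelated (Z)-enolate (the other geometry would press isopropyl against OPMB), and O-sulfonylation (enol triflate formation) fixes OTf cis to OPMB.

**Step 6**
Reactants: 4 [(1R,2R)-2-iodo-1-methylcyclopropyl]methanol; 10 (Z)-1-[(4-methoxybenzyl)oxy]-3-methylbut-1-en-2-yl trifluoromethanesulfonate
Product: 13 {(1S,2R)-2-[(Z)-1-[(4-methoxybenzyl)oxy]-3-methylbut-1-en-2-yl]-1-methylcyclopropyl}methanol, via dilithium alkoxide–cyclopropyllithium 11 (not isolated), via cyclopropylzinc chloride 12 (not isolated)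
Conditions: 4, MeLi (1.05 equiv), Et2O, −78 °C; t-BuLi (2.1 equiv), −78 °C; ZnCl2 (2.2 equiv, THF), −78 → 0 °C; then 10, Pd(PPh3)4 (5 mol %), THF, rt → 40 °C
Reagents that add atoms: none
Why: Iodine–lithium exchange on the pre-formed alkoxide (which cannot migrate as a silyl ether could), transmetallation to zinc and Negishi coupling all go with retention at the cyclopropyl carbon and at the alkenyl triflate, so the alkenyl group stays cis to CH2OH and the enol oxygen ends up cis to the ring.

**Step 7**
Reactants: 13 {(1S,2R)-2-[(Z)-1-[(4-methoxybenzyl)oxy]-3-methylbut-1-en-2-yl]-1-methylcyclopropyl}methanol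
Product: 14 (1S,2S)-2-[(Z)-1-[(4-methoxybenzyl)oxy]-3-methylbut-1-en-2-yl]-1-methylcyclopropane-1-carbaldehyde
Conditions: Dess–Martin periodinane, pyridine, CH2Cl2, 0 °C → rt
Reagents that add atoms: none
Why: Dess–Martin oxidation buffered with pyridine gives the non-enolisable aldehyde without acid that would hydrolyse the enol ether.

**Step 8**
Reactants: 14 (1S,2S)-2-[(Z)-1-[(4-methoxybenzyl)oxy]-3-methylbut-1-en-2-yl]-1-methylcyclopropane-1-carbaldehyde; 15 but-3-en-2-one
Product: 16 1-{(1S,2S)-2-[(Z)-1-[(4-methoxybenzyl)oxy]-3-methylbut-1-en-2-yl]-1-methylcyclopropyl}pentane-1,4-dione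
Conditions: 3-benzyl-5-(2-hydroxyethyl)-4-methylthiazolium chloride (20 mol %), Et3N (0.5 equiv), 1,4-dioxane, 70 °C
Reagents that add atoms: none
Why: Stetter reaction: the thiazolylidene turns the aldehyde into an acyl anion equivalent (Breslow intermediate) that adds 1,4 to the enone, giving the 1,4-diketone under weakly basic conditions that spare the enol ether.

**Step 9**
Reactants: 16 1-{(1S,2S)-2-[(Z)-1-[(4-methoxybenzyl)oxy]-3-methylbut-1-en-2-yl]-1-methylcyclopropyl}pentane-1,4-dione
Product: 18 3-{(1S,2R)-2-[(Z)-1-[(4-methoxybenzyl)oxy]-3-methylbut-1-en-2-yl]-1-methylcyclopropyl}cyclopent-2-en-1-one, via aldol adduct 17 (not isolated)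
Conditions: KOt-Bu (0.3 equiv), t-BuOH/THF, 0 °C → rt
Reagents that add atoms: none
Why: Intramolecular aldol condensation: only the methyl ketone enolate can reach the cyclopropyl ketone through a five-membered ring, and E1cB dehydration gives the 3-substituted cyclopentenone, the low temperature keeping the cis-divinylcyclopropane from rearranging while base is present.

**Step 10**
Reactants: 18 3-{(1S,2R)-2-[(Z)-1-[(4-methoxybenzyl)oxy]-3-methylbut-1-en-2-yl]-1-methylcyclopropyl}cyclopent-2-en-1-one
Product: 19 (5R,6S)-6-[(4-methoxybenzyl)oxy]guaia-1(10),7-dien-4-one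
Conditions: toluene (degassed, 0.01 M), 110 °C, silylated glass, no additive; product filtered and used at once
Reagents that add atoms: none
Why: The reaction is a concerted [3,3] sigmatropic shift of the cis-divinylcyclopropane through a boat transition state with both alkenes folded over the three-membered ring; the C8–C10 σ bond breaks as the C5–C6 σ bond forms, and the released ring strain makes it irreversible. The closest known reaction type is the thermal Cope rearrangement of β-(cis-2-vinylcyclopropyl) enones used to annulate seven-membered rings. Ring B is closed by joining the two alkene termini C5 and C6, that is by a pericyclic 3→7 ring expansion of the cyclopropane and not by an exo or endo cyclisation. C5 and C6 are created together by chirality transfer from C10 and C8: ring A forces H5 into the inside position of the boat and the (Z)-enol ether puts O6 inside as well, so H5 and O6 end up cis (H5/H6 trans) and the (1S,2R)-cyclopropane gives 5R,6S. The step needs this stereospecific pathway to outrun one-centre stereomutation of the cyclopropane and loss of PMBOH from the β-alkoxy ketone, which the cis geometry fixed in steps 2 and 6, the single enol ether geometry from step 5 and neutral, base-free conditions should secure.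

**Step 11**
Reactants: 19 (5R,6S)-6-[(4-methoxybenzyl)oxy]guaia-1(10),7-dien-4-one
Product: 20 (5R,6S)-6-[(4-methoxybenzyl)oxy]guaia-1(10),4(15),7-triene
Conditions: Cp2TiMe2 (3 equiv), toluene/THF, 65 °C, dark
Reagents that add atoms: dimethyltitanocene (C[Ti](C)(C1C=CC=C1)C1C=CC=C1)
Why: Petasis methylenation: the non-basic titanium methylidene olefinates the ketone through an oxatitanacyclobutane without enolising C5, so neither epimerisation nor β-elimination of the C6 ether should intervene.

**Step 12**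
Reactants: 20 (5R,6S)-6-[(4-methoxybenzyl)oxy]guaia-1(10),4(15),7-triene
Product: 21 (4S,5R,6S)-6-[(4-methoxybenzyl)oxy]guaia-1(10),7-dien-4-ol
Conditions: Co(acac)2 (20 mol %), PhSiH3 (2 equiv), O2 (1 atm), THF, 0 °C → rt
Reagents that add atoms: dioxygen (O=O)
Why: Mukaiyama hydration: hydrogen-atom transfer from the cobalt hydride goes to the least hindered, 1,1-disubstituted alkene, and the tertiary C4 radical is captured by O2 on the face of H5, anti to the C5–C6 bond, which should place OH cis to H5 and set C4.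

**Step 13**
Reactants: 21 (4S,5R,6S)-6-[(4-methoxybenzyl)oxy]guaia-1(10),7-dien-4-ol
Product: 23 (4S,5R,6R,7R,8S)-6-[(4-methoxybenzyl)oxy]guai-1(10)-ene-4,8-diol, via alkylborane 22 (not isolated)
Conditions: BH3·THF (3 equiv), THF, 0 °C → rt; then NaOH, H2O2, 0 °C
Reagents that add atoms: hydrogen peroxide (OO)
Why: Hydroboration–oxidation: borane adds syn to the trisubstituted C7=C8 with boron on C8, on the face of H6 that is anti to C5 (C6–O lying near the alkene plane), and oxidation with retention should give H7 and O8 both trans to O6, while the tetrasubstituted C1=C10 stays out.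

**Step 14**
Reactants: 23 (4S,5R,6R,7R,8S)-6-[(4-methoxybenzyl)oxy]guai-1(10)-ene-4,8-diol; 24 angelic acid, (Z)-2-methylbut-2-enoic acid
Product: 26 (4S,5R,6R,7R,8S)-4-hydroxy-6-[(4-methoxybenzyl)oxy]guai-1(10)-en-8-yl (Z)-2-methylbut-2-enoate, via mixed anhydride 25 (not isolated)
Conditions: 24, 2,4,6-trichlorobenzoyl chloride, Et3N, toluene, rt; then 23, 75 °C
Reagents that add atoms: none
Why: Yamaguchi-type esterification through the mixed anhydride acylates only the secondary C8 hydroxyl and, run without a nucleophilic catalyst, should keep the (Z)-alkene of the angelate.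

**Step 15**
Reactants: 26 (4S,5R,6R,7R,8S)-4-hydroxy-6-[(4-methoxybenzyl)oxy]guai-1(10)-en-8-yl (Z)-2-methylbut-2-enoate
Product: 27 (4S,5R,6R,7S,8S)-4,6-dihydroxyguai-1(10)-en-8-yl (Z)-2-methylbut-2-enoate
Conditions: DDQ, CH2Cl2/pH 7 buffer, 0 °C → rt
Reagents that add atoms: none
Why: Oxidative PMB ether cleavage: DDQ abstracts the benzylic hydride and water hydrolyses the oxocarbenium ion, leaving ester and alkenes untouched.

**Step 16**
Reactants: 27 (4S,5R,6R,7S,8S)-4,6-dihydroxyguai-1(10)-en-8-yl (Z)-2-methylbut-2-enoate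
Product: 28 (4S,5R,6R,7R,8S)-6-acetoxy-4-hydroxyguai-1(10)-en-8-yl (Z)-2-methylbut-2-enoate (target)
Conditions: Ac2O, DMAP (cat.), pyridine, CH2Cl2, 0 °C → rt
Reagents that add atoms: acetic anhydride (CC(=O)OC(C)=O)
Why: DMAP-catalysed acylation esterifies the secondary C6 hydroxyl, the tertiary C4 hydroxyl being too hindered to react under these conditions.

**Compound list**

1 | prop-2-yn-1-ol | C#CCO | starting material
2 | bromomagnesium (Z)-3-(bromomagnesio)-2-methylprop-2-en-1-olate | Br[Mg]OC/C(C)=C\[Mg]Br | intermediate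
3 | (Z)-3-iodo-2-methylprop-2-en-1-ol | OC/C(C)=C\I | intermediate
4 | [(1R,2R)-2-iodo-1-methylcyclopropyl]methanol (iodine cis to CH2OH) | OC[C@@]1(C)C[C@H]1I | intermediate
5 | (4-methoxyphenyl)methanol | COc1ccc(CO)cc1 | starting material
6 | 2-chloro-N-methoxy-N-methylacetamide | CON(C)C(=O)CCl | starting material
7 | N-methoxy-2-[(4-methoxybenzyl)oxy]-N-methylacetamide | CON(C)C(=O)COCc1ccc(OC)cc1 | intermediate
8 | 1-[(4-methoxybenzyl)oxy]-3-methylbutan-2-one | CC(C)C(=O)COCc1ccc(OC)cc1 | intermediate
9 | lithium (Z)-1-[(4-methoxybenzyl)oxy]-3-methylbut-1-en-2-olate | [Li]O/C(C(C)C)=C\OCc1ccc(OC)cc1 | intermediate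
10 | (Z)-1-[(4-methoxybenzyl)oxy]-3-methylbut-1-en-2-yl trifluoromethanesulfonate (OTf cis to OPMB) | FC(F)(F)S(=O)(=O)O/C(C(C)C)=C\OCc1ccc(OC)cc1 | intermediate
11 | lithium [(1S,2R)-2-lithio-1-methylcyclopropyl]methanolate (configuration of 4 retained) | [Li]OC[C@@]1(C)C[C@H]1[Li] | intermediate
12 | chlorozinc [(1R,2R)-2-(chlorozincio)-1-methylcyclopropyl]methanolate (configuration of 4 retained) | Cl[Zn]OC[C@@]1(C)C[C@H]1[Zn]Cl | intermediate
13 | {(1S,2R)-2-[(Z)-1-[(4-methoxybenzyl)oxy]-3-methylbut-1-en-2-yl]-1-methylcyclopropyl}methanol | OC[C@@]1(C)C[C@H]1/C(C(C)C)=C\OCc1ccc(OC)cc1 | intermediate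
14 | (1S,2S)-2-[(Z)-1-[(4-methoxybenzyl)oxy]-3-methylbut-1-en-2-yl]-1-methylcyclopropane-1-carbaldehyde | O=C[C@@]1(C)C[C@H]1/C(C(C)C)=C\OCc1ccc(OC)cc1 | intermediate
15 | but-3-en-2-one | CC(=O)C=C | starting material
16 | 1-{(1S,2S)-2-[(Z)-1-[(4-methoxybenzyl)oxy]-3-methylbut-1-en-2-yl]-1-methylcyclopropyl}pentane-1,4-dione | CC(=O)CCC(=O)[C@@]1(C)C[C@H]1/C(C(C)C)=C\OCc1ccc(OC)cc1 | intermediate
17 | 3-hydroxy-3-{(1S,2S)-2-[(Z)-1-[(4-methoxybenzyl)oxy]-3-methylbut-1-en-2-yl]-1-methylcyclopropyl}cyclopentan-1-one (carbinol epimers) | O=C1CCC(O)(C1)[C@@]2(C)C[C@H]2/C(C(C)C)=C\OCc3ccc(OC)cc3 | intermediate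
18 | 3-{(1S,2R)-2-[(Z)-1-[(4-methoxybenzyl)oxy]-3-methylbut-1-en-2-yl]-1-methylcyclopropyl}cyclopent-2-en-1-one (alkenyl groups cis on the cyclopropane) | O=C1CCC(=C1)[C@@]2(C)C[C@H]2/C(C(C)C)=C\OCc3ccc(OC)cc3 | intermediate
19 | (5R,6S)-6-[(4-methoxybenzyl)oxy]guaia-1(10),7-dien-4-one (H5 and O6 cis) | O=C1CCC2=C(C)CC=C(C(C)C)[C@@H](OCc3ccc(OC)cc3)[C@H]12 | intermediate
20 | (5R,6S)-6-[(4-methoxybenzyl)oxy]guaia-1(10),4(15),7-triene | C=C1CCC2=C(C)CC=C(C(C)C)[C@@H](OCc3ccc(OC)cc3)[C@H]12 | intermediate
21 | (4S,5R,6S)-6-[(4-methoxybenzyl)oxy]guaia-1(10),7-dien-4-ol (4-OH cis to H5) | C[C@]1(O)CCC2=C(C)CC=C(C(C)C)[C@@H](OCc3ccc(OC)cc3)[C@H]12 | intermediate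
22 | C8-boryl adduct of 21 (BH2 on C8 trans to O6, H7 cis to it; C4–O–BH2) | B[C@H]1CC(C)=C2CC[C@](C)(OB)[C@H]2[C@H](OCc3ccc(OC)cc3)[C@@H]1C(C)C | intermediate
23 | (4S,5R,6R,7R,8S)-6-[(4-methoxybenzyl)oxy]guai-1(10)-ene-4,8-diol | O[C@H]1CC(C)=C2CC[C@](C)(O)[C@H]2[C@H](OCc3ccc(OC)cc3)[C@@H]1C(C)C | intermediate
24 | angelic acid, (Z)-2-methylbut-2-enoic acid | C/C=C(/C)C(=O)O | starting material
25 | (Z)-2-methylbut-2-enoic 2,4,6-trichlorobenzoic anhydride | C/C=C(/C)C(=O)OC(=O)c1c(Cl)cc(Cl)cc1Cl | intermediate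
26 | (4S,5R,6R,7R,8S)-4-hydroxy-6-[(4-methoxybenzyl)oxy]guai-1(10)-en-8-yl (Z)-2-methylbut-2-enoate | C/C=C(/C)C(=O)O[C@H]1CC(C)=C2CC[C@](C)(O)[C@H]2[C@H](OCc3ccc(OC)cc3)[C@@H]1C(C)C | intermediate
27 | (4S,5R,6R,7S,8S)-4,6-dihydroxyguai-1(10)-en-8-yl (Z)-2-methylbut-2-enoate | C/C=C(/C)C(=O)O[C@H]1CC(C)=C2CC[C@](C)(O)[C@H]2[C@H](O)[C@@H]1C(C)C | intermediate
28 | (4S,5R,6R,7R,8S)-6-acetoxy-4-hydroxyguai-1(10)-en-8-yl (Z)-2-methylbut-2-enoate | C/C=C(/C)C(=O)O[C@H]1CC(C)=C2CC[C@](C)(O)[C@H]2[C@H](OC(C)=O)[C@@H]1C(C)C | target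

**Totals.** Total step count: 16. Longest linear sequence: 14 steps (steps 3–16, from 5 and 6); the branch from 1 (steps 1, 2, 6–16) is 13 steps.

**Steps most likely to fail**

Step 10 (key step). The alkoxy group sits inside the boat and raises the barrier. At the temperature then needed, the β-alkoxy ketone being formed may lose 4-methoxybenzyl alcohol by β-elimination or epimerise at C5, and the cyclopropane may start to stereomutate. The fallback removes the carbonyl group before the ring expansion. It sets out from 18: Wittig methylenation (Ph3P=CH2, THF, 0 °C) should give 1-{(1S,2R)-2-[(Z)-1-[(4-methoxybenzyl)oxy]-3-methylbut-1-en-2-yl]-1-methylcyclopropyl}-3-methylidenecyclopent-1-ene F1. Thermolysis of this triene in toluene should pass through the same boat transition state and give triene 20 directly, where the route is rejoined; no enolisable ketone is present while the product is hot, and step 11 falls away.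

Step 8. The hindered α-quaternary aldehyde may fail to form the acyl anion equivalent, or the cis-alkoxyvinyl aldehyde may drift into its dihydrooxepine valence isomer (retro-Claisen shift) faster than it is intercepted. The fallback brings in the four carbons as a nucleophile. It sets out from 14: addition of [3-(tert-butyldimethylsilyloxy)butyl]magnesium bromide (THF, −78 °C) should give 4-(tert-butyldimethylsilyloxy)-1-{(1S,2R)-2-[(Z)-1-[(4-methoxybenzyl)oxy]-3-methylbut-1-en-2-yl]-1-methylcyclopropyl}pentan-1-ol F2. TBAF then gives 1-{(1S,2R)-2-[(Z)-1-[(4-methoxybenzyl)oxy]-3-methylbut-1-en-2-yl]-1-methylcyclopropyl}pentane-1,4-diol F3, and pyridine-buffered Dess–Martin oxidation of both carbinols returns to the route at diketone 16.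

Step 12. Hydrogen-atom transfer may not stay on the exocyclic alkene: hydration of C7=C8, autoxidation at the doubly allylic C5–H and C9–H2 positions, or poor facial discrimination in the capture of O2. The fallback is a polar hydration, oxymercuration–demercuration, which discriminates strongly in favour of 1,1-disubstituted alkenes. It sets out from 20: Hg(OAc)2 in THF/water should give, by attack of water on C4 from the open face, (4S,5R,6S)-15-(acetoxymercurio)-6-[(4-methoxybenzyl)oxy]guaia-1(10),7-dien-4-ol F4. NaBH4/NaOH then replaces mercury by hydrogen and returns to the route at 21.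

**Further compounds**

F1 | step 10 | 1-{(1S,2R)-2-[(Z)-1-[(4-methoxybenzyl)oxy]-3-methylbut-1-en-2-yl]-1-methylcyclopropyl}-3-methylidenecyclopent-1-ene | C=C1CCC(=C1)[C@@]2(C)C[C@H]2/C(C(C)C)=C\OCc3ccc(OC)cc3
F2 | step 8 | 4-(tert-butyldimethylsilyloxy)-1-{(1S,2R)-2-[(Z)-1-[(4-methoxybenzyl)oxy]-3-methylbut-1-en-2-yl]-1-methylcyclopropyl}pentan-1-ol (carbinol epimers) | CC(O[Si](C)(C)C(C)(C)C)CCC(O)[C@@]1(C)C[C@H]1/C(C(C)C)=C\OCc1ccc(OC)cc1
F3 | step 8 | 1-{(1S,2R)-2-[(Z)-1-[(4-methoxybenzyl)oxy]-3-methylbut-1-en-2-yl]-1-methylcyclopropyl}pentane-1,4-diol (carbinol epimers) | CC(O)CCC(O)[C@@]1(C)C[C@H]1/C(C(C)C)=C\OCc1ccc(OC)cc1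
F4 | step 12 | (4S,5R,6S)-15-(acetoxymercurio)-6-[(4-methoxybenzyl)oxy]guaia-1(10),7-dien-4-ol | CC(=O)O[Hg]C[C@]1(O)CCC2=C(C)CC=C(C(C)C)[C@@H](OCc3ccc(OC)cc3)[C@H]12
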